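Time is short in this flask: 40 min are allowed, but the noon run, which is this same flask followed so far, is down to 1% of target by 2.50 min.

| flask | substrate | remark | time |
|---|---|---|---|
| noon | 0.80 M | the very flask that is asked about, followed so far |  |
| dusk | 0.40 M | run made earlier |  |
| flask | 0.80 M |  | 40 min |

| run | time / min | target / % |
|---|---|---|
| noon | 0.167 | 30 |
| noon | 0.250 | 42 |
| noon | 0.500 | 68 |
| noon | 1.33 | 19 |
| noon | 2.50 | 1 |
| noon | 6.00 | 0 |
| noon | 12.0 | 0 |
| dusk | 0.417 | 65 |
| dusk | 0.833 | 35 |
| dusk | 2.00 | 6 |
| dusk | 4.00 | 0 |
| dusk | 8.00 | 0 |
| dusk | 20.0 | 0 |
| dusk | 40.0 | 0 |

(scatter of a reading: 2 percentage points)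

- the numbers in the tables scatter with a standard deviation of 2 percentage points

- when, up to 40 min, the flask holds most target
- the amount of target, in percent of the substrate charged, at that time

So you work with what is left. In the dusk run target falls from 35% to 6% between 0.833 min and 2.00 min, a first-order loss of 1.51 min⁻¹. Allowing for that loss, the noon reading of 42% at 0.250 min means target is made at 2.02 min⁻¹ in fractions of the charge, so the noon charge lasts 0.496 min, far less than the time allowed.

But does the pace hold at a smaller charge? If formation is zero order in substrate, the dusk charge, half the noon one, lasts half as long, and this gives 64.6% at 0.417 min, where the dusk run read 65%.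

So I reckon with the survival share, the fraction of target made at a steady pace that still stands when the charge ends: one minus the fraction left after the charge's lifetime, divided by loss constant times lifetime. For this flask that is 70.4% at 0.496 min.

The forecast says 0.5 min and 70%, holding that “the maximum comes when substrate runs out”, and my reckoning agrees.

The flask peaks at 0.490 min with 63.7%.

    target → over-reaction product (k = 0.0245 s⁻¹)
    substrate + target → side product (k = 0.00104 M⁻¹ s⁻¹)
    substrate → target, rate k3*[substrate]/(1 + ([substrate]/sat3)) (0.0875 M, k = 0.382 s⁻¹)

At that moment 6.54% of the flask's charge is still substrate, and of the charge no longer substrate 68.2% stands as target, beside a survival share of 70.4%. For a neighbouring flask, the same but with 2.0 M of substrate, the same pace in M per minute gives the charge a reckoned lifetime of 1.24 min and a survival share of 45.2%, and target in that neighbouring flask peaks at 44.8%.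

The readings were generated by integration for substances that don't exist; the scatter is artificial.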